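## Retrosynthetic overview
1. The C7 chain (12 carbons plus 4-hydroxyphenyl) comes off by Lewis-acid alkynylation of a cis-fused bicyclic methyl ketal (oxocarbenium), then Sonogashira coupling and full hydrogenation.
2. The THF ring, the Cd stereocentre and the cis ring fusion come from a tandem hemiketalisation/oxa-Michael closure of a γ-acetonyl-γ-methylbutenolide. The lactone ring is already present.
3. The butenolide comes from Nef conversion of a γ-(2-nitropropyl)butenolide. That adduct comes from an organocatalytic vinylogous Michael addition of α-angelica lactone to 2-nitropropene, which sets the first stereocentre (the quaternary Cc).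

Assumptions:
- 2-nitropropene is taken as commercial, or freshly made from 2-nitro-1-propanol and phthalic anhydride.
- 1,11-dodecadiyne is taken as commercial, or made from 1,8-dibromooctane and lithium acetylide·EDA.
- The target is (1S,5S,7S)-7-[12-(4-hydroxyphenyl)dodecyl]-1,7-dimethyl-2,6-dioxabicyclo[3.3.0]octan-3-one. In this framework, C1 is the lactone-O-bearing quaternary carbon, C5 is the ring-fusion CH and C7 is the chain-bearing carbon.
- In the target the chain sits on the convex face, cis to the C1-Me and C5-H.

## Route

**Step 1**
Reactants: 1 α-angelica lactone (5-methylfuran-2(3H)-one); 2 2-nitropropene.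
Product: 3 (S)-5-methyl-5-(2-nitropropyl)furan-2(5H)-one (about 1:1 epimers at the nitro-bearing CH).
Conditions: 10 mol% quinine-derived bifunctional squaramide, toluene, −20 °C, 2 added slowly, 48 h.
Reagents that add atoms: none.
Why: This is an organocatalytic vinylogous Michael addition. The amine deprotonates 1 to the 2-oxidofuran dienolate and the squaramide binds the nitroalkene. γ-Attack on one face of the dienolate sets the quaternary carbon, which is C1 of the target, as S. The catalyst enantiomer is chosen to give S. The nitro-CH stereocentre is destroyed in Step 2.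

**Step 2**
Reactants: 3.
Product: 4 (S)-5-methyl-5-(2-oxopropyl)furan-2(5H)-one.
Conditions: TiCl3 (aq.), NH4OAc buffer, THF/H2O, rt.
Reagents that add atoms: water, O.
Why: This is a buffered reductive (McMurry) Nef reaction. It converts the secondary nitroalkane to the methyl ketone under mild conditions that leave the butenolide and the quaternary centre untouched.

**Step 3**
Reactants: 4.
Product: 5 (1S,5S)-7-methoxy-1,7-dimethyl-2,6-dioxabicyclo[3.3.0]octan-3-one, cis-fused, as a mixture of C7 epimers.
Conditions: MeOH (0.1 M), 20 mol% DBU, 0 °C to rt, then quench with AcOH.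
Reagents that add atoms: methanol, CO.
Why: Proposed new method: the ketone and MeOH equilibrate with a hemiketal alkoxide. This alkoxide adds 5-exo-trig to the β-carbon of the γ,γ-disubstituted butenolide, and the former carbonyl carbon is trapped as a methyl ketal. The tether can only deliver oxygen to the face bearing the Cb chain, so the C5 stereocentre forms with the cis ring fusion (a trans-fused [3.3.0] system is inaccessible). The closest known reactions are tandem hemiketalisation/oxa-Michael cascades of hydroxy-enones and base-mediated oxa-Michael cyclisations of tethered alcohols onto butenolides. Both C7 epimers ionise to the same oxocarbenium in Step 4, so their ratio does not matter.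

**Step 4**
Reactants: 5; 6 1,11-dodecadiyne.
Product: 7 (1S,5S,7R)-7-(dodeca-1,11-diyn-1-yl)-1,7-dimethyl-2,6-dioxabicyclo[3.3.0]octan-3-one.
Conditions: 6 (3 equiv) + n-BuLi (1.5 equiv) + Et2AlCl (1.5 equiv), THF/hexane, −78 to 0 °C to make the mono-alkynylalane; add 5 in CH2Cl2, −78 to 0 °C.
Reagents that add atoms: none beyond reactant 6 (C#CCCCCCCCCC#C).
Why: This is Lewis-acid ionisation of the methyl ketal followed by alkynylation of the cyclic oxocarbenium, as in C-glycosylation. The alkynyl group attacks the convex face of the cis-bicycle, the face carrying the C1-Me and C5-H. This puts the chain cis to them and the C7-Me endo, matching the target. The descriptor at C7 reads R here only because the alkynyl group outranks the ring CH2 in CIP priority; the geometry is the same as in the target. The excess diyne prevents double alkylation.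

**Step 5**
Reactants: 7; 8 4-iodophenol.
Product: 9 (1S,5S,7R)-7-[12-(4-hydroxyphenyl)dodeca-1,11-diyn-1-yl]-1,7-dimethyl-2,6-dioxabicyclo[3.3.0]octan-3-one.
Conditions: Pd(PPh3)2Cl2 (5 mol%), CuI (10 mol%), Et3N, THF, rt, degassed.
Reagents that add atoms: none beyond reactant 8.
Why: Sonogashira coupling occurs only at the terminal alkyne. The free phenol, lactone and tertiary ether are unaffected, and no stereocentre is touched.

**Step 6**
Reactants: 9.
Product: 10 plakortone N.
Conditions: H2 (1 atm), 10% Pd/C, EtOAc, rt.
Reagents that add atoms: none (H2 adds hydrogen only).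
Why: Catalytic hydrogenation reduces both alkynes (aryl alkyne and internal dialkyl alkyne) to the saturated (CH2)12 chain. The phenol, lactone and saturated tertiary ether survive, and all three stereocentres are already set.

## Compound list
1 | α-angelica lactone (5-methylfuran-2(3H)-one) | CC1=CCC(=O)O1 | starting material
2 | 2-nitropropene | CC(=C)[N+](=O)[O-] | starting material
3 | (S)-5-methyl-5-(2-nitropropyl)furan-2(5H)-one | C[C@]1(CC(C)[N+](=O)[O-])C=CC(=O)O1 | intermediate
4 | (S)-5-methyl-5-(2-oxopropyl)furan-2(5H)-one | C[C@]1(CC(C)=O)C=CC(=O)O1 | intermediate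
5 | (1S,5S)-7-methoxy-1,7-dimethyl-2,6-dioxabicyclo[3.3.0]octan-3-one (C7 epimers) | CC1(OC)C[C@]2(C)OC(=O)C[C@@H]2O1 | intermediate
6 | 1,11-dodecadiyne | C#CCCCCCCCCC#C | starting material
7 | (1S,5S,7R)-7-(dodeca-1,11-diynyl)-1,7-dimethyl-2,6-dioxabicyclo[3.3.0]octan-3-one | C[C@]1(C#CCCCCCCCCC#C)C[C@]2(C)OC(=O)C[C@@H]2O1 | intermediate
8 | 4-iodophenol | Oc1ccc(I)cc1 | starting material
9 | (1S,5S,7R)-7-[12-(4-hydroxyphenyl)dodeca-1,11-diynyl]-1,7-dimethyl-2,6-dioxabicyclo[3.3.0]octan-3-one | C[C@]1(C#CCCCCCCCCC#Cc2ccc(O)cc2)C[C@]2(C)OC(=O)C[C@@H]2O1 | intermediate
10 | plakortone N, (1S,5S,7S)-7-[12-(4-hydroxyphenyl)dodecyl]-1,7-dimethyl-2,6-dioxabicyclo[3.3.0]octan-3-one | C[C@]1(CCCCCCCCCCCCc2ccc(O)cc2)C[C@]2(C)OC(=O)C[C@@H]2O1 | target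

## Summary
Total steps: 6. Longest linear sequence: 6, from α-angelica lactone.

Three steps most likely to fail:
1. **Step 4 (C7 diastereoselectivity).**
   - Risks: the angular C1-Me on the convex face may lower the exo/endo selectivity, or ionisation may occur at the ring C–O or the C1–O lactone bond.
   - Fallback: allylate 5 with allyl-TMS/BF3·OEt2 (known C-glycoside-type chemistry), then cross-metathesise with 11-(4-acetoxyphenyl)undec-1-ene, hydrogenate, and remove the acetate with K2CO3/MeOH. Separate C7 epimers by chromatography if needed.
2. **Step 3 (proposed new cascade).**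
   - Risk: the ketal equilibrium may lie on the open-chain side.
   - Fallback: add the lithiated diyne to ketone 4 with CeCl3 at −78 °C, then close the ring by DBU-catalysed oxa-Michael of the tertiary propargylic alkoxide. This sets C7 by 1,3-induction, and the epimers are separated at the stage of compound 7.
3. **Step 1 (enantioselectivity with the small, reactive nitroalkene).**
   - Fallback: Pd-catalysed asymmetric γ-allylation of 1 with methallyl carbonate using a Trost-type ligand, followed by selective ozonolysis of the 1,1-disubstituted alkene. This gives 4 directly.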